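The data come from a simulation for an exercise; noise was put on by code.

- Follow L = ln x − x, not the target itself, where x is the target as a fraction of the starting material charged.

| setting | dusk | spring | dawn | epsilon | zeta |
|---|---|---|---|---|---|
| starting material | 0.11 M | 0.11 M | 0.11 M | 0.11 M | 0.11 M |
| partner | 0.143 M | 0.143 M | 0.071 M | 0.143 M | 0.143 M |
| second substrate | 0.011 M | 0.044 M | 0.022 M | 0.0220 M | 0.0220 M |
| remark | run made earlier | run made earlier | run made earlier |  |  |
| time |  |  |  | 2.0 h | 5.0 h |

| run | time / min | target / % | starting material / % |
|---|---|---|---|
| dusk | 8.00 | 73.3 | 27.4 |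
| dusk | 25.0 | 77.6 | 24.5 |
| dusk | 40.0 | 73.5 | 26.3 |
| dusk | 60.0 | 67.2 | 32.4 |
| dusk | 90.0 | 60.7 | 39.7 |
| dusk | 120 | 55.3 | 47.2 |
| spring | 8.00 | 68.7 | 31.4 |
| spring | 25.0 | 74.1 | 24.7 |
| spring | 40.0 | 71.2 | 27.6 |
| spring | 60.0 | 66.4 | 33.9 |
| spring | 90.0 | 60.8 | 40.8 |
| spring | 120 | 55.4 | 42.5 |
| dawn | 25.0 | 45.6 | 52.0 |
| dawn | 50.0 | 44.1 | 56.6 |
| dawn | 80.0 | 39.1 | 59.7 |
| dawn | 90.0 | 40.0 | 61.6 |
| dawn | 120 | 35.3 | 62.7 |

(scatter of a reading: 1 percentage point)

- the earlier runs were read with a standard deviation of 1 percentage point

- which of these there is most of at the end, counted by the starting material in it, epsilon (target / starting material)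
- which of these there is most of at the end, counted by the starting material in it, zeta (target / starting material)
- how much there is at the end of the one of these that leads, in percent of the starting material charged: epsilon
- how much there is at the end of the one of these that leads, in percent of the starting material charged: zeta

- Dusk is the neighbour that looks nearly the same as epsilon: it has the same starting material and partner and differs in its second substrate, 0.011 M against 0.0220 M.
- Spring, with 0.044 M of second substrate, reads 55.4% of target at 120 min, and dusk reads 55.3%. The two lie 0.1 points apart, with a scatter of 1 point on each reading, so epsilon, read at that same time, is set at their mean, 55.4% target. Zeta is the same charge left until 5.0 h.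
- Target and starting material sum to near 100%, so the working assumption is a fast pre-equilibrium, x/(1 − x) proportional to free partner, with that free partner small and lost first-order. Then every bit of partner lost pulls target apart, and integration gives L falling in a straight line, at a slope that contains no partner charge.
- From the means of dusk and spring, L is −1.07 at 60.0 min and −1.14 at 120 min. L therefore falls at 0.00123 min⁻¹, the drain rate s, the amount of L lost per minute.
- Carried on to 5.0 h, L reaches −1.37. Solving for x gives my own figure for zeta, 36.9% target, so 63.1% starting material.
- The forecast names target for epsilon at 55% (51% to 59%) and starting material for zeta at 70% (61% to 78%), holding that the second substrate “plays no kinetic part”. For zeta, my figure stands below its 70%.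
- Epsilon gives 55.6% of target, and zeta gives 62.4% of starting material.

    starting material + partner ⇌ target (K = 210 M⁻¹, k = 3.06 M⁻¹ min⁻¹)
    second substrate + partner ⇌ second product (K = 19.8 M⁻¹, k = 2.08 M⁻¹ min⁻¹)
    partner → decomposed reagent (k = 0.0290 min⁻¹)
    partner ⇌ dormant form (K = 16.0, k = 0.0259 min⁻¹)

- At zeta's end, free partner stands at 1.78% of its charge and decomposed reagent at 0.0599 M. Between the two flasks' readings, the target values give a drain rate of 0.00117 min⁻¹, against s of 0.00123 min⁻¹. The neighbour of zeta charged with 0.036 M of partner can hold at most x = 0.327 as target. Started there, s gives L = −1.81 at 5.00 h, so x = 20.0%. That neighbour holds 14.6% target.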